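## Retrosynthetic overview

- The target comes from a late, face-selective epoxidation of the less hindered ring alkene of a cis-5,6-disubstituted cyclohexa-1,3-diene; the side-chain ketone comes from its carbinol.
- The cyclohexadiene comes from a photochemical conrotatory 6π closure of an acyclic tetraene pyranone (new ring bond between the side-chain-bearing carbon and the pyranone-bearing quaternary carbon); a carbinol-to-pyranone hydrogen bond relays the side-chain stereocentre to both ring stereocentres.
- The tetraene comes from a Negishi union of a (2E,4Z)-iododienyl pyranone with a dienylzirconium made from a chiral enyne.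
- The iododienyl pyranone comes from a 6-ethyl γ-pyranone (triketide lactonisation, O-methylation) and (Z)-3-iodo-2-methylacrolein; the enyne comes from an enantiopure C4 alkynol and propanal (Marshall–Tamaru), then methylation, hydrostannation and Stille alkynylation.
- Ring order: pyranone (step 2), carbocycle (step 13), oxirane (step 15).

Assumption: the five starting materials are catalogue chemicals, the alkynol enantiopure (≥98% ee).

## Route

Step 1
Reactants: 1 methyl 2-methyl-3-oxopentanoate; 2 N-methoxy-N-methylpropanamide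
Product: 3 methyl 2,4-dimethyl-3,5-dioxoheptanoate (stereoisomer and tautomer mixture)
Conditions: NaH, THF, 0 °C; n-BuLi, −10 °C; 2, −78 → 0 °C; aq. HCl
Reagents that add atoms: none
Why: γ-Acylation of the β-keto ester dianion (Claisen-type acylation) with a Weinreb amide stops at the stable tetrahedral chelate, so no over-addition occurs and no stereocentre needs control.

Step 2
Reactants: 3 methyl 2,4-dimethyl-3,5-dioxoheptanoate
Product: 4 6-ethyl-4-hydroxy-3,5-dimethyl-2H-pyran-2-one
Conditions: DBU, PhMe, 80 °C; aq. HCl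
Reagents that add atoms: none
Why: Base-mediated enol lactonisation (intramolecular transesterification of the δ-oxo enol onto the methyl ester) closes the 4-hydroxy-2-pyranone with loss of methanol.

Step 3
Reactants: 4 6-ethyl-4-hydroxy-3,5-dimethyl-2H-pyran-2-one
Product: 6 6-ethyl-2-methoxy-3,5-dimethyl-4H-pyran-4-one, via methoxypyrylium triflate 5 (not isolated)
Conditions: MeOTf, CH2Cl2, rt; aq. NaHCO3
Reagents that add atoms: methyl trifluoromethanesulfonate COS(=O)(=O)C(F)(F)F
Why: O-Alkylation at the lactone carbonyl oxygen, the most nucleophilic site of a 4-hydroxy-2-pyranone, gives pyrylium 5, whose deprotonation is the 2-methoxy-4-pyranone; the minor 4-methoxy-2-pyranone is removed by chromatography.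

Step 4
Reactants: 7 prop-2-yn-1-ol
Product: 9 (Z)-3-iodo-2-methylprop-2-en-1-ol, via vinylmagnesium alkoxide 8 (not isolated)
Conditions: MeMgBr (2.5 equiv), CuI (10 mol %), THF, −10 °C → rt; I2, −78 → 0 °C; H2O
Reagents that add atoms: methylmagnesium bromide C[Mg]Br; iodine II
Why: Copper-catalysed anti-carbomagnesiation of the propargylic alkoxide (Duboudin reaction) through the five-membered chelate 8, then iodinolysis with retention, fixes the Z geometry.

Step 5
Reactants: 9 (Z)-3-iodo-2-methylprop-2-en-1-ol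
Product: 10 (Z)-3-iodo-2-methylprop-2-enal
Conditions: MnO2, CH2Cl2, rt, dark; used at once
Reagents that add atoms: none
Why: Allylic alcohol oxidation on MnO2 is neutral and leaves the vinyl iodide and its Z geometry untouched.

Step 6
Reactants: 6 6-ethyl-2-methoxy-3,5-dimethyl-4H-pyran-4-one; 10 (Z)-3-iodo-2-methylprop-2-enal
Product: 13 6-[(2E,4Z)-5-iodo-4-methylpenta-2,4-dien-2-yl]-2-methoxy-3,5-dimethyl-4H-pyran-4-one, via lithium aldolate 11 (not isolated), via allylic mesylate 12 (not isolated)
Conditions: LiN(SiMe3)2, THF, −78 °C; 10; MsCl, −78 → 0 °C; DBU, rt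
Reagents that add atoms: none
Why: Vinylogous aldol addition of the lithiated 6-ethyl group followed by E1cB elimination of the mesylate gives the conjugated E alkene (pyranone trans to the chain), while the Z vinyl iodide has no anti β-hydrogen and survives DBU.

Step 7
Reactants: 14 (S)-but-3-yn-2-ol
Product: 15 (S)-but-3-yn-2-yl methanesulfonate
Conditions: MsCl, Et3N, CH2Cl2, −78 °C
Reagents that add atoms: methanesulfonyl chloride CS(=O)(=O)Cl
Why: O-Sulfonylation does not touch the stereocentre (retention).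

Step 8
Reactants: 15 (S)-but-3-yn-2-yl methanesulfonate; 16 propanal
Product: 18 (3S,4R)-4-methylhex-5-yn-3-ol, via allenylzinc mesylate 17 (not isolated)
Conditions: Pd(OAc)2 (5 mol %), PPh3 (5 mol %), ZnEt2 (3 equiv), THF, −78 → −20 °C; 1 M HCl
Reagents that add atoms: none
Why: Marshall–Tamaru propargylation: anti SN2' oxidative addition to zerovalent palladium, transmetalation to allenylzinc 17 and SE2' addition through a cyclic chair transition state carry the bought stereocentre over with net inversion (giving 4R) and set the anti 3S carbinol, which is oxidised away later.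

Step 9
Reactants: 18 (3S,4R)-4-methylhex-5-yn-3-ol
Product: 19 (3S,4R)-4-methylhept-5-yn-3-ol
Conditions: n-BuLi (2.1 equiv), THF, −78 → 0 °C; MeI (1.05 equiv); H2O
Reagents that add atoms: iodomethane CI
Why: In the alkoxide/acetylide dianion only the acetylide carbon is alkylated by one equivalent of MeI in THF (acetylide alkylation), and neither stereocentre is affected.

Step 10
Reactants: 19 (3S,4R)-4-methylhept-5-yn-3-ol
Product: 20 (3S,4R,5E)-4-methyl-6-(tributylstannyl)hept-5-en-3-ol
Conditions: Bu3SnH, Pd(PPh3)2Cl2 (2 mol %), THF, 0 °C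
Reagents that add atoms: tributyltin hydride CCCC[SnH](CCCC)CCCC
Why: Palladium-catalysed syn-hydrostannation puts tin on the less hindered methyl-bearing alkyne carbon, away from the branched stereocentre, giving the E stannane.

Step 11
Reactants: 20 (3S,4R,5E)-4-methyl-6-(tributylstannyl)hept-5-en-3-ol
Product: 21 (3S,4R,5E)-4,6-dimethylnon-5-en-7-yn-3-ol
Conditions: 1-bromoprop-1-yne, Pd(PPh3)4 (5 mol %), DMF, rt
Reagents that add atoms: 1-bromoprop-1-yne CC#CBr
Why: Stille coupling of the alkenylstannane with the alkynyl bromide proceeds with retention of alkene geometry and tolerates the free hydroxyl.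

Step 12
Reactants: 21 (3S,4R,5E)-4,6-dimethylnon-5-en-7-yn-3-ol; 13 6-[(2E,4Z)-5-iodo-4-methylpenta-2,4-dien-2-yl]-2-methoxy-3,5-dimethyl-4H-pyran-4-one
Product: 23 6-[(2E,4Z,6E,8E,10R,11S)-11-hydroxy-4,6,8,10-tetramethyltrideca-2,4,6,8-tetraen-2-yl]-2-methoxy-3,5-dimethyl-4H-pyran-4-one, via dienylzirconocene chloride 22 (not isolated)
Conditions: Cp2Zr(H)Cl (2.1 equiv), THF, rt, dark; 13, ZnCl2 (20 mol %), Pd(PPh3)4 (5 mol %), rt; cold 0.5 M HCl
Reagents that add atoms: none
Why: syn-Hydrozirconation of the enyne at the methyl terminus and zinc-assisted, palladium-catalysed Negishi coupling with retention on both partners deliver the (E,Z,E,E) tetraene, which has no low-barrier thermal electrocyclisation at room temperature.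

Step 13
Reactants: 23 6-[(2E,4Z,6E,8E,10R,11S)-11-hydroxy-4,6,8,10-tetramethyltrideca-2,4,6,8-tetraen-2-yl]-2-methoxy-3,5-dimethyl-4H-pyran-4-one
Product: 25 6-[(1R,6S)-6-[(2E,4R,5S)-5-hydroxy-4-methylhept-2-en-2-yl]-1,3,5-trimethylcyclohexa-2,4-dien-1-yl]-2-methoxy-3,5-dimethyl-4H-pyran-4-one, via Z-pyranonyl tetraene 24 (not isolated)
Conditions: hν (365 nm), degassed methylcyclohexane/PhMe 4:1, 1 mM, −40 °C, to the photostationary state; then hν (313 nm), −40 °C
Reagents that add atoms: none
Why: Proposed new method: a hydroxyl-templated, substrate-relayed diastereoselective photochemical 6π electrocyclisation — 365 nm light isomerises the pyranone-proximal alkene E→Z (the twisted isomer 24 stops absorbing there and accumulates), 313 nm light then closes its helical Z,Z,E-triene conrotatorily (pyranone inside, dienyl outside, hence the cis relationship of dienyl and pyranone) faster than the helix can invert, so the ground-state helix ratio is copied into the product; in the non-polar solvent the carbinol O–H hydrogen-bonds the pyranone carbonyl and, with the allylic hydrogen of the (R)-methyl stereocentre held in the alkene plane by A(1,3) strain, a simple model predicts that only the helix leading to the (1R,6S) ring can keep this macrocyclic hydrogen bond, so the bought stereocentre sets both ring stereocentres; the closest known reactions are the unselective photochemical conrotatory 6π closures of polyene pyranones and hydrogen-bond-templated photocycloadditions.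

Step 14
Reactants: 25 6-[(1R,6S)-6-[(2E,4R,5S)-5-hydroxy-4-methylhept-2-en-2-yl]-1,3,5-trimethylcyclohexa-2,4-dien-1-yl]-2-methoxy-3,5-dimethyl-4H-pyran-4-one
Product: 26 6-[(1R,6S)-1,3,5-trimethyl-6-[(2E,4R)-4-methyl-5-oxohept-2-en-2-yl]cyclohexa-2,4-dien-1-yl]-2-methoxy-3,5-dimethyl-4H-pyran-4-one
Conditions: Dess–Martin periodinane, NaHCO3, CH2Cl2, 0 °C
Reagents that add atoms: none
Why: Buffered Dess–Martin oxidation of the secondary carbinol is fast and near-neutral, so the α-methyl β,γ-unsaturated ketone is formed without epimerisation or alkene migration.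

Step 15
Reactants: 26 6-[(1R,6S)-1,3,5-trimethyl-6-[(2E,4R)-4-methyl-5-oxohept-2-en-2-yl]cyclohexa-2,4-dien-1-yl]-2-methoxy-3,5-dimethyl-4H-pyran-4-one
Product: 27 2-methoxy-3,5-dimethyl-6-[(1S,2R,3R,6R)-1,3,5-trimethyl-2-[(2E,4R)-4-methyl-5-oxohept-2-en-2-yl]-7-oxabicyclo[4.1.0]hept-4-en-3-yl]-4H-pyran-4-one
Conditions: DMDO (1.05 equiv), acetone, −40 → −20 °C
Reagents that add atoms: dimethyldioxirane CC1(C)OO1
Why: Electrophilic epoxidation under steric approach control: the diene is more nucleophilic than the side-chain alkene (deactivated by the allylic ketone), its C2=C3 alkene is shielded by the quaternary carbon, and the C4=C5 alkene is attacked on the face opposite the pseudoaxial dienyl group and the pyranone, which sets both oxirane stereocentres.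

## Compound list

1 | methyl 2-methyl-3-oxopentanoate | CCC(=O)C(C)C(=O)OC | starting material
2 | N-methoxy-N-methylpropanamide | CCC(=O)N(C)OC | starting material
3 | methyl 2,4-dimethyl-3,5-dioxoheptanoate (stereoisomer and tautomer mixture) | CCC(=O)C(C)C(=O)C(C)C(=O)OC | intermediate
4 | 6-ethyl-4-hydroxy-3,5-dimethyl-2H-pyran-2-one | CCc1oc(=O)c(C)c(O)c1C | intermediate
5 | 6-ethyl-4-hydroxy-2-methoxy-3,5-dimethylpyrylium trifluoromethanesulfonate | CCc1[o+]c(OC)c(C)c(O)c1C.[O-]S(=O)(=O)C(F)(F)F | intermediate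
6 | 6-ethyl-2-methoxy-3,5-dimethyl-4H-pyran-4-one | CCc1oc(OC)c(C)c(=O)c1C | intermediate
7 | prop-2-yn-1-ol | OCC#C | starting material
8 | bromomagnesium (Z)-3-(bromomagnesio)-2-methylprop-2-en-1-olate (Mg cis to the CH2O group) | Br[Mg]OC/C(C)=C\[Mg]Br | intermediate
9 | (Z)-3-iodo-2-methylprop-2-en-1-ol | OC/C(C)=C\I | intermediate
10 | (Z)-3-iodo-2-methylprop-2-enal | O=C/C(C)=C\I | intermediate
11 | lithium (Z)-5-iodo-2-(6-methoxy-3,5-dimethyl-4-oxo-4H-pyran-2-yl)-4-methylpent-4-en-3-olate (diastereomer mixture) | COc1oc(C(C)C(O[Li])/C(C)=C\I)c(C)c(=O)c1C | intermediate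
12 | (Z)-5-iodo-2-(6-methoxy-3,5-dimethyl-4-oxo-4H-pyran-2-yl)-4-methylpent-4-en-3-yl methanesulfonate (diastereomer mixture) | COc1oc(C(C)C(OS(C)(=O)=O)/C(C)=C\I)c(C)c(=O)c1C | intermediate
13 | 6-[(2E,4Z)-5-iodo-4-methylpenta-2,4-dien-2-yl]-2-methoxy-3,5-dimethyl-4H-pyran-4-one | COc1oc(/C(C)=C/C(C)=C\I)c(C)c(=O)c1C | intermediate
14 | (S)-but-3-yn-2-ol | C[C@H](O)C#C | starting material
15 | (S)-but-3-yn-2-yl methanesulfonate | C[C@H](OS(C)(=O)=O)C#C | intermediate
16 | propanal | CCC=O | starting material
17 | (aR)-buta-1,2-dien-1-ylzinc methanesulfonate | C[CH]=[C@]=[CH][Zn]OS(C)(=O)=O | intermediate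
18 | (3S,4R)-4-methylhex-5-yn-3-ol (anti) | CC[C@H](O)[C@H](C)C#C | intermediate
19 | (3S,4R)-4-methylhept-5-yn-3-ol | CC[C@H](O)[C@H](C)C#CC | intermediate
20 | (3S,4R,5E)-4-methyl-6-(tributylstannyl)hept-5-en-3-ol | CC[C@H](O)[C@H](C)/C=C(\C)[Sn](CCCC)(CCCC)CCCC | intermediate
21 | (3S,4R,5E)-4,6-dimethylnon-5-en-7-yn-3-ol | CC[C@H](O)[C@H](C)/C=C(\C)C#CC | intermediate
22 | dienylzirconocene chloride: Cp2Zr(Cl) on C2 of the (6R,7S)-4,6-dimethylnona-2,4-dien-2-yl unit (Zr trans to C4 across C2=C3; 4E), a second Cp2Zr(Cl) on the C7 oxygen | CC[C@H](O[Zr](Cl)(C1C=CC=C1)C1C=CC=C1)[C@H](C)/C=C(\C)/C=C(\C)[Zr](Cl)(C1C=CC=C1)C1C=CC=C1 | intermediate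
23 | 6-[(2E,4Z,6E,8E,10R,11S)-11-hydroxy-4,6,8,10-tetramethyltrideca-2,4,6,8-tetraen-2-yl]-2-methoxy-3,5-dimethyl-4H-pyran-4-one | CC[C@H](O)[C@H](C)/C=C(\C)/C=C(\C)/C=C(C)\C=C(/C)c1oc(OC)c(C)c(=O)c1C | intermediate
24 | 6-[(2Z,4Z,6E,8E,10R,11S)-11-hydroxy-4,6,8,10-tetramethyltrideca-2,4,6,8-tetraen-2-yl]-2-methoxy-3,5-dimethyl-4H-pyran-4-one | CC[C@H](O)[C@H](C)/C=C(\C)/C=C(\C)/C=C(C)\C=C(\C)c1oc(OC)c(C)c(=O)c1C | intermediate
25 | 6-[(1R,6S)-6-[(2E,4R,5S)-5-hydroxy-4-methylhept-2-en-2-yl]-1,3,5-trimethylcyclohexa-2,4-dien-1-yl]-2-methoxy-3,5-dimethyl-4H-pyran-4-one (dienyl and pyranone cis) | CC[C@H](O)[C@H](C)/C=C(\C)[C@H]1C(C)=CC(C)=C[C@@]1(C)c1oc(OC)c(C)c(=O)c1C | intermediate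
26 | 6-[(1R,6S)-1,3,5-trimethyl-6-[(2E,4R)-4-methyl-5-oxohept-2-en-2-yl]cyclohexa-2,4-dien-1-yl]-2-methoxy-3,5-dimethyl-4H-pyran-4-one | CCC(=O)[C@H](C)/C=C(\C)[C@H]1C(C)=CC(C)=C[C@@]1(C)c1oc(OC)c(C)c(=O)c1C | intermediate
27 | 2-methoxy-3,5-dimethyl-6-[(1S,2R,3R,6R)-1,3,5-trimethyl-2-[(2E,4R)-4-methyl-5-oxohept-2-en-2-yl]-7-oxabicyclo[4.1.0]hept-4-en-3-yl]-4H-pyran-4-one (oxirane trans to side chain and pyranone) | CCC(=O)[C@H](C)/C=C(\C)[C@H]1[C@]2(C)O[C@@H]2C(C)=C[C@@]1(C)c1oc(OC)c(C)c(=O)c1C | target

## Step count and risk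

Total step count: 15. Longest linear sequence: 9 steps (steps 7 to 15).

Steps most likely to fail:

Step 13 (the proposed new step). Risks are a weak hydrogen-bond relay (low diastereomer ratio), direct closure of 23 to the trans ring isomer, and closure through the pyranone double bond. The fallback sets out from 23 and comes back at 25. Heating 23 in toluene at 110–140 °C (sealed tube, dark) triggers the known thermal disrotatory 6π electrocyclisation of E,Z,E polyene pyranones, in which both large terminal groups are outside and the same cis ring results. With no stereochemical relay it gives 25 together with about an equal amount of its ring diastereomer 6-[(1S,6R)-6-[(2E,4R,5S)-5-hydroxy-4-methylhept-2-en-2-yl]-1,3,5-trimethylcyclohexa-2,4-dien-1-yl]-2-methoxy-3,5-dimethyl-4H-pyran-4-one F3, which is removed by preparative HPLC; 25 then continues to step 14.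

Step 15. The two ring alkenes are both trisubstituted, so site selectivity rests on sterics alone, and the side-chain alkene may compete. The fallback sets out from 26 and comes back at 27. Photooxygenation (O2, tetraphenylporphyrin, visible light, CH2Cl2, −78 °C) adds singlet oxygen across the cyclic diene on the face opposite the dienyl group and the pyranone, giving the 2,3-dioxabicyclo[2.2.2]oct-5-ene endoperoxide of 26 F4. Triphenylphosphine then attacks the less hindered peroxide oxygen (on the secondary carbon), and the tertiary alkoxide closes in SN2' fashion to the same vinyl oxirane 27.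

Step 12. The coupling joins two trisubstituted alkenyl partners, and residual Zr–H may attack the pyranone. The fallback sets out from 21 and 13 and comes back at 23. The zirconium species 22 made from 21 is quenched with iodine to give (3S,4R,5E,7E)-8-iodo-4,6-dimethylnona-5,7-dien-3-ol F1. Iodide 13 is converted with hexabutylditin and Pd(PPh3)4 (PhMe, 80 °C) into 2-methoxy-3,5-dimethyl-6-[(2E,4Z)-4-methyl-5-(tributylstannyl)penta-2,4-dien-2-yl]-4H-pyran-4-one F2. A Stille coupling of F1 and F2 (Pd(PPh3)4, copper thiophene-2-carboxylate Cu(O2CC4H3S), DMF, rt, dark) then gives 23.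

Further compounds
F1 | step 12 | (3S,4R,5E,7E)-8-iodo-4,6-dimethylnona-5,7-dien-3-ol | CC[C@H](O)[C@H](C)/C=C(\C)/C=C(\C)I
F2 | step 12 | 2-methoxy-3,5-dimethyl-6-[(2E,4Z)-4-methyl-5-(tributylstannyl)penta-2,4-dien-2-yl]-4H-pyran-4-one | COc1oc(/C(C)=C/C(C)=C\[Sn](CCCC)(CCCC)CCCC)c(C)c(=O)c1C
F3 | step 13 | 6-[(1S,6R)-6-[(2E,4R,5S)-5-hydroxy-4-methylhept-2-en-2-yl]-1,3,5-trimethylcyclohexa-2,4-dien-1-yl]-2-methoxy-3,5-dimethyl-4H-pyran-4-one | CC[C@H](O)[C@H](C)/C=C(\C)[C@@H]1C(C)=CC(C)=C[C@]1(C)c1oc(OC)c(C)c(=O)c1C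
F4 | step 15 | 2,3-dioxabicyclo[2.2.2]oct-5-ene endoperoxide of 26 (O–O bridge across the two diene termini, on the face opposite the dienyl group and the pyranone) | CCC(=O)[C@H](C)/C=C(\C)[C@H]1[C@]2(C)OO[C@@H](C(C)=C2)[C@@]1(C)c1oc(OC)c(C)c(=O)c1C
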